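The numbers of this flask are made up, and the outcome is calculated.

Start each flask from the charge below and read it at the asked time, without letting the sample stand.

| setting | east | south-west | west | north-west | north |
|---|---|---|---|---|---|
| substrate | 0.060 M | 0.080 M | 0.12 M | 0.20 M | 0.30 M |
| time | 15 min | 15 min | 15 min | 15 min | 15 min |

    substrate + 2 target → 3 target (k1 = 5.7 /M²/s)
    substrate → target (k2 = 4.0 × 10⁻⁵ /s)
    target ⇌ isomer of the product (K3 = 0.28, k3 = 8.2 × 10⁻⁴ /s)

- share of target in all that became target or isomer of the product for east, south-west, west, north-west, north, in this order
- how that number moves from the first to the last of them (falls all the way / falls, then rises / rises all the way / hardly changes / rises, then falls)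

- two of one species on the left: rate k times its square, two consumed each time
- "hardly changes" means that all values lie within two and a half points (for a concentration: within two and a half percent of the largest)
- run time (east): 15 min

**In the flask.** The slow uncatalysed step turns 3.60 % of a charge into target in 15 min. The autocatalytic step matches it once [target] reaches 0.00265 M.

**When you come.** At that feed, east needs 18.4 min to reach this level, later than your reading, so expect east still quiet. North needs 3.68 min, well before the reading, so expect its burst early.

**Leave alone.** Don't let a sample wait. Target and isomer of the product drift towards a target share of 78.1 % with 3.08 min, the relaxation half-life: the natural log of 2 over the sum of the forward and reverse constants of the isomer step. That is shorter than the run, so fresh target reads high and old target reads near 78.1 %.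

**My reckoning.** Fed steadily, east reads 84.4 %. North, taken as fresh target when it reaches 0.00265 M and relaxing from then on, reads 79.8 %. I can't place the burst in the flasks between, so I give no peak height. Taking one of them, caught in its burst, as fresh target with nothing isomerised and setting it against these ends, I expect the row to go: rises, then falls.

**The forecast.** It reads 85.3 %, 86.5 %, 91 %, 86 %, 81.5 %: rises, then falls. Its east stands above mine. It puts the west burst late, “leaving the freshly made target little time to isomerise”.

**The result.** The flasks give 85.2 %, 86.1 %, 91.4 %, 84.2 %, 81.1 %: rises, then falls, and the forecast holds within its margin. West stands highest, read with 84.5 % of its substrate left, and the row turns at 0.13 M.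

**North relaxing.** At 7.50 min the north flask holds target 94.0 %, isomer of the product 6.02 % and substrate 0 %, so its feed has stopped. Let the excess over 78.1 % relax for the remaining 7.50 min at 3.08 min, and the north share comes to 81.0 %. The reverse step carries part of that north share: the same north run without it ends at 64.6 %.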